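A closed, stirred vessel at constant temperature and volume turns free monomer into monomer in chains under an initiator, with a little impurity present. The teal run was made with half the free monomer of the flask now asked about.

common to all: impurity 0.52 mM
- teal: free monomer 0.10 M; initiator 5 mM; run made earlier
- flask: free monomer 0.20 M; initiator 5.0 mM; time 1.0 h

- teal (time / min: monomer in chains / %, free monomer / %): 1.00: 57.7, 33.7; 1.50: 75.8, 14.7; 2.50: 86.0, 2.0; 4.00: 88.7, 0.5; 8.00: 88.9, 0.5; 12.0: 89.5, 0.1

(scatter of a reading: 0.5 percentage points)

- the numbers in the tables scatter with a standard deviation of 0.5 percentage points
- the reaction counts as stopped when no species that holds the free monomer changes by six tenths of a point or more over the second half of the time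

* at 1.0 h, what has stopped the reaction, if anything has (forward and back rates have come level / no working catalyst is left / all of the free monomer has reacted / it is still moving)
* the monomer in chains standing at 1.0 h, as a percentage of the free monomer charged

Down the teal table, free monomer falls from 33.7 % at 1.00 min to 2.0 % at 2.50 min. Read as a pseudo-first-order decay, that is 1.88 min⁻¹, a half-life of 0.368 min.

Across each row, the two columns fall short of the charge, by 8.6 percentage points in the first row and 10 points in the last. In the last row that gap is 10.4 mM, more than the 0.52 mM of impurity charged, and it grows as free monomer is consumed. So the ratio of monomer in chains to free monomer consumed is worth reading. It is 87.0 % in the first row and 87.8 % in the third, and the last three rows pooled give 89.4 %, each reading scattering by 0.5 points. This nearly constant number is frozen as the chain share, c(monomer in chains) over free monomer consumed.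

Carrying the half-life and the share to the doubled charge is this reckoning's assumption. The flask's 60 min is far longer than the half-life, so free monomer should be consumed, and monomer in chains should stand at 89.4 % of the charge.

The forecast names the same end, all of the free monomer has reacted, and gives 89.6 %, close to the 89.4 % of this reckoning, on the ground that “A proportional share doesn't depend on monomer charged”.

The flask gives all of the free monomer has reacted, with 0 % free monomer and 88.5 % monomer in chains at 1.0 h.

    monomer in chains ⇌ isomer of the product (K = 0.130, k = 0.280 s⁻¹)
    initiator + impurity → spent initiator (k = 830 L mol⁻¹ s⁻¹)
    free monomer + living end → monomer in chains + living end, rate k3*[living end]*[free monomer] (k = 11.0 L mol⁻¹ s⁻¹)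
    free monomer + initiator → living end + monomer in chains (k = 0.190 L mol⁻¹ s⁻¹)

The flask also holds 11.5 % isomer of the product at 1.00 h, a species the chain share does not name. The neighbouring flask takes 0.020 M of initiator, its other charges and time as in the flask. Its free monomer stands at 0 %, so the same reckoning gives 89.4 %. It holds more living end than the flask, 0.00925 M against 0.00352 M, and its monomer in chains stands at 88.5 %.

The runs are calculated with constants of no real substance.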